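## Structural features

Compound 22 consists of two benzene rings joined only by an ether oxygen; there is no further ring and no chain longer than the prenyl group. Ring A is a methyl benzoate with the ester on C1, a prenyl ether on C2, a methyl group on C4 and the aryloxy oxygen on C6, so the ester carbon is flanked on both sides by oxygen-bearing carbons. Ring B is attached through the oxygen on C1' and carries a hydroxymethyl group on C2' and methoxy groups on C4' and C6'. There is no stereocentre, and the one alkene bears two identical methyl groups, so no configuration has to be set. The fragile parts are the prenyl ether (acid, electrophiles, pericyclic side reactions), the benzylic alcohol ortho to the ether oxygen (ionisation in acid) and, during the synthesis, the silyl groups on carbon and oxygen. The real difficulty is the hindered diaryl ether: the oxygen on C1' sits between two ortho substituents, and C6 of ring A lies next to C1, the position between the two oxygens of the orcinol skeleton that electrophilic substitution does not reach. The route exploits the fact that C1 (carboxyl carbon) and C6 (ether oxygen) are neighbours beside the oxygenated C2: they are the two carbons of a 3-alkoxybenzyne, with the right polarity for an oxygen nucleophile at C6 and a one-carbon electrophile at C1.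

## Logic of the disconnections

22 ⇒ 20 + 21. The bond cut is the O–CH2 bond of the allylic ether on C2 of ring A. The prenyl group is the part least tolerant of arynes, organolithium reagents and acid, so it is attached last. The gain is that every earlier step runs on a molecule without an alkene. The demand is an alkylation that takes the phenol and leaves the benzylic alcohol of ring B alone; a carbonate base secures this through the difference in acidity.

20 ⇒ 19. Two O–H bonds are replaced by an O–CH2OCH3 bond on the C2 oxygen and an O–Si bond on the benzylic oxygen. The C2 oxygen must travel without an alkene and without an acidic proton, and the benzylic oxygen without a proton. The gain is that one acid treatment removes both groups. The demand is cleavage without ionising the benzylic position.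

19 ⇒ 18. The bond cut is the O–CH3 bond of the ester, because the key step delivers a carboxylate. The demand is esterification through the carboxylate oxygen, since the carboxyl carbon is shielded by two ortho substituents.

18 ⇒ 9 + 13 + 14 (through 16). The bonds cut are C6–O of the diaryl ether and C1–C of the carboxyl group. Cutting both at once turns ring A into an aryne whose two reactive carbons are exactly C1 and C6. The gain is the largest of the route: a hindered diaryl ether and a carboxyl group flanked by two ortho substituents become one aryne precursor, one phenol and a gas. The demands are regiocontrol across the aryne (from the C2 oxygen), the absence of any proton source, and an oxygen substituent on C2 that cannot react with the aryne.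

9 ⇒ 7 ⇒ 3 ⇒ 2 ⇒ 1. The bonds cut in turn are O–S of the triflate (through 8), C–Si on the carbon between the oxygens, the carbamate C–O bond and the acetal O–CH2 bond. The carbamate is both the directing group for metalation and the masked triflate oxygen. The gain is a symmetrical, cheap diphenol as starting point. The demands are one desymmetrising mono-protection and metalation at the doubly activated carbon only.

13 ⇒ 12 ⇒ 11 ⇒ 10. The bonds cut are the benzylic O–Si bond, a C–H bond of the CH2 group (carbonyl reduction) and the aryl–CHO bond ortho to the phenol. Ring B is thus bought with its oxygens in place. The demand is formylation at the phenol-ortho position and not at the positions activated by the methoxy groups.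

## Other disconnections considered

Alternative 1: The cut runs through ring B (C1'–C2' and C1'–C6'), which is rebuilt on a coumaranone.
- Forward step: the C2 carbanion of coumaranone A1 (catalytic KOt-Bu) adds in Michael fashion to the enone arm and then to the ynone arm of ketone A2, closing the spiro-cyclohexenone A3. Dehydrogenation to dienone A4, methoxide attack on the furanone carbonyl with C–C cleavage to phenol A5, O-methylation and desilylation would lead to 22.
- In favour: the spiroannulation is an established base-catalysed reaction class, the ester necessarily ends up ortho to the ether oxygen, and the ring opening is driven by aromatisation.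
- Against: ring B is assembled from an acyclic ketone although its aromatic pattern can be bought. Two stereocentres are made only to be destroyed. A dehydrogenation must be run beside a prenyl ether. A1 carries its acyl carbon on the position of 1 between the two oxygens, which direct acylation does not reach, so A1 needs a directed metalation of its own.
- Comparison: on mechanism this alternative is the better, because its key bond formation belongs to a known class while the chosen coupling is an extension. On structure it is the poorer, since it passes through a non-aromatic ring B. On step economy it is also the poorer: four operations follow its key step against three, and both partners take longer to prepare.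

Alternative 2: The cut goes through ring A at C5–C6 and C1–C2.
- Forward step: silyl dienolate A6 adds with its terminal carbon to the oxygen-bearing alkyne carbon of aryloxypropiolate A7 (made from 13). The propiolate α-carbon then bonds to the ketene acetal carbon, either in concert or by vinylogous Michael addition followed by Claisen-type closure. Loss of MeOSiMe3 aromatises ring A to phenol A8; prenylation and desilylation would finish.
- In favour: the ring A oxygen arrives as a free phenol, so neither a protecting group nor a statistical desymmetrisation of 1 is needed. Regiochemistry follows from the polarity of both partners.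
- Against: A7 is a push–pull alkyne whose reacting carbon is deactivated by the aryloxy donor and shielded by the doubly ortho-substituted ring B. Forcing conditions are likely. After conjugate addition the aryloxide is a good leaving group, so addition–elimination may expel ring B instead of closing ring A. Making A7 needs a strongly basic elimination on a silyl-protected substrate.
- Comparison: on step economy this alternative is the equal of the chosen plan or slightly the better. On structure the two are equal in using ring B intact, while the chosen plan takes ring A ready-made from 1. On mechanism both rest on an untested extension of a known class, but the chosen plan has a short detour through known reactions with the same two fragments, which this alternative lacks.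

Alternative 3: The cut goes through ring A at C4–C5 and C1–C6.
- Forward step: the 3-carbomethoxy-2-pyrone A9 and the aryl ethynyl ether A10 (from 13) combine in an inverse-demand Diels–Alder reaction. The unsubstituted alkyne carbon bonds to the methyl-bearing pyrone carbon and the oxygen-bearing one to the ester-bearing carbon. The bridged lactone expels CO2 to give A11, from which only the silyl group has to be removed.
- In favour: it is the most convergent plan. Every substituent of ring A, prenyl ether and ester included, is in place at the key step. Loss of CO2 is irreversible and regiochemistry is set by polarity.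
- Against: the 4-alkoxy group makes A9 a vinylogous carbonate and no longer an electron-poor diene. The 6-methyl group sits on the carbon that must bond first. The heat required invites Claisen rearrangement of the prenyl vinylogous ester and decomposition of A10.
- Comparison: on structure this alternative is the better (one step after the key step, no protecting group on ring A). On step economy it is the equal or slightly the better. On mechanism the chosen plan is preferred: aryne formation and phenoxide addition run at or below room temperature, where every sensitive group survives, whereas this cycloaddition is electronically mismatched and cannot be run cold.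

Key step: step 8

Remark: 22 has no stereocentre and no stereogenic alkene; reagents that appear only on Conditions lines are taken as purchased.

## Route

Step 1
Reactants: 1 orcinol (5-methylbenzene-1,3-diol)
Product: 2 3-(methoxymethoxy)-5-methylphenol
Conditions: NaH (1 equiv), MOMCl (1 equiv), 1 in twofold excess, THF/DMF, 0 °C → rt
Reagents that add atoms: chloromethyl methyl ether, COCCl
Why: Williamson-type O-alkylation of the monophenoxide; keeping 1 in excess over base and alkylating agent holds double alkylation down, and the water-soluble surplus of 1 is washed out and reused.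

Step 2
Reactants: 2 3-(methoxymethoxy)-5-methylphenol
Product: 3 3-(methoxymethoxy)-5-methylphenyl N-(propan-2-yl)carbamate
Conditions: i-PrNCO, Et3N (cat.), CH2Cl2, rt
Reagents that add atoms: isopropyl isocyanate, CC(C)N=C=O
Why: Base-catalysed addition of the phenol to the isocyanate (carbamoylation); the N–H carbamate is chosen because it directs metalation and can later be removed by a mild E1cB elimination.

Step 3
Reactants: 3 3-(methoxymethoxy)-5-methylphenyl N-(propan-2-yl)carbamate
Product: 7 3-(methoxymethoxy)-5-methyl-2-(trimethylsilyl)phenyl N-(propan-2-yl)carbamate, via N-silyl carbamate 4 (not isolated), via aryllithium 5 (not isolated), via N-silyl C-silyl carbamate 6 (not isolated)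
Conditions: TBSOTf (1.05 equiv), TMEDA, Et2O, 0 °C → rt; n-BuLi, TMEDA, −78 °C; TMSCl, −78 °C → rt; cold aq NaHSO4 (brief)
Reagents that add atoms: chlorotrimethylsilane, C[Si](C)(C)Cl
Why: Directed ortho-metalation: N-silylation in the flask masks the N–H, the carbamate and the acetal oxygen together direct n-BuLi/TMEDA to the carbon between them, and silylation at −78 °C outruns the anionic ortho-Fries rearrangement; the N–Si bond is hydrolysed on work-up.

Step 4
Reactants: 7 3-(methoxymethoxy)-5-methyl-2-(trimethylsilyl)phenyl N-(propan-2-yl)carbamate
Product: 9 3-(methoxymethoxy)-5-methyl-2-(trimethylsilyl)phenyl trifluoromethanesulfonate, via silylphenol 8 (not isolated)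
Conditions: DBU, Et2NH, MeCN, 40 °C; then PhNTf2, rt
Reagents that add atoms: N-phenylbis(trifluoromethanesulfonimide), O=S(=O)(N(c1ccccc1)S(=O)(=O)C(F)(F)F)C(F)(F)F
Why: DBU removes the carbamate N–H and E1cB loss of isopropyl isocyanate (trapped by Et2NH as a urea) gives the phenoxide of 8, which is O-sulfonylated in the same flask by the mild triflyl donor; no acid touches the C–Si bond, which is prone to protodesilylation.

Step 5
Reactants: 10 2,4-dimethoxyphenol
Product: 11 2-hydroxy-3,5-dimethoxybenzaldehyde
Conditions: (CH2O)n, MgCl2, Et3N, MeCN, reflux; then 1 M HCl
Reagents that add atoms: paraformaldehyde (as formaldehyde), C=O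
Why: Casnati–Skattebøl ortho-formylation: the ArOMgCl phenoxide delivers formaldehyde to the only free ortho position and a second formaldehyde takes up hydride from the hydroxymethyl intermediate, so the carbons activated by the methoxy groups are not attacked.

Step 6
Reactants: 11 2-hydroxy-3,5-dimethoxybenzaldehyde
Product: 12 2-(hydroxymethyl)-4,6-dimethoxyphenol
Conditions: NaBH4, MeOH, 0 °C; aq NH4Cl
Reagents that add atoms: none
Why: Hydride reduction of the aldehyde; near-neutral work-up avoids o-quinone methide formation from the electron-rich salicyl alcohol.

Step 7
Reactants: 12 2-(hydroxymethyl)-4,6-dimethoxyphenol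
Product: 13 2-[(tert-butyldimethylsilyloxy)methyl]-4,6-dimethoxyphenol
Conditions: TBSCl (1.05 equiv), imidazole, CH2Cl2, 0 °C
Reagents that add atoms: tert-butyldimethylsilyl chloride, CC(C)(C)[Si](C)(C)Cl
Why: Chemoselective silyl ether formation: the unhindered primary alcohol is silylated faster than the hydrogen-bonded phenol that sits between two ortho substituents.

Step 8
Reactants: 13 2-[(tert-butyldimethylsilyloxy)methyl]-4,6-dimethoxyphenol, 9 3-(methoxymethoxy)-5-methyl-2-(trimethylsilyl)phenyl trifluoromethanesulfonate, 14 carbon dioxide
Product: 18 2-{2-[(tert-butyldimethylsilyloxy)methyl]-4,6-dimethoxyphenoxy}-6-(methoxymethoxy)-4-methylbenzoic acid, via potassium phenoxide 15 (not isolated), via aryne 16 (not isolated), via aryl anion 17 (not isolated)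
Conditions: 13 (1.5 equiv), KH, THF, 0 °C; 18-crown-6, KF, CO2 (1 atm), 9 added slowly, 0 °C → rt; cold 1 M HCl to pH 4
Reagents that add atoms: none
Why: Proposed new method: fluoride (KF solubilised by 18-crown-6) attacks the silicon of 9 and triflate departs, releasing aryne 16; the oxygen of phenoxide 15 adds to the aryne carbon remote from the methoxymethoxy group (C6 of ring A), and the aryl anion 17 formed at C1 is carboxylated by dissolved CO2, so the C6–O and C1–CO2 bonds form in one operation. The closest known reaction types are the fluoride-induced three-component coupling of arynes with amines and CO2 to anthranilic acids and the aryne O-arylation of phenols; the combination of a phenoxide with CO2 capture has not been shown. No ring is closed and no stereocentre is formed. Regioselectivity across the aryne is required and is secured by the 3-alkoxy group, whose inductive pull makes the distal carbon the more electrophilic and stabilises the charge developing on the carbon next to it; the bulk of the doubly ortho-substituted phenoxide works in the same sense. Carboxylation must beat protonation of 17, which is why the phenoxide is preformed with KH (H2 the only by-product), why THF replaces the C–H acidic acetonitrile, and why the benzylic oxygen of ring B is silylated. Binding of CO2 to the phenoxide oxygen is reversible, as carbamate formation is in the amine version, so free 15 stays available, and slow addition of 9 keeps 16 dilute so that neither 17 nor the product carboxylate adds to a second aryne. The acetal on the ring A oxygen offers no alkene for an intramolecular ene reaction with the aryne, which a prenyl ether would.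

Step 9
Reactants: 18 2-{2-[(tert-butyldimethylsilyloxy)methyl]-4,6-dimethoxyphenoxy}-6-(methoxymethoxy)-4-methylbenzoic acid
Product: 19 methyl 2-{2-[(tert-butyldimethylsilyloxy)methyl]-4,6-dimethoxyphenoxy}-6-(methoxymethoxy)-4-methylbenzoate
Conditions: MeI, K2CO3, DMF, rt
Reagents that add atoms: iodomethane, CI
Why: SN2 O-alkylation of the carboxylate; the acid does not esterify by the Fischer method because of its two ortho substituents, but its carboxylate oxygen is unhindered, and base leaves the acetal and the silyl ether untouched.

Step 10
Reactants: 19 methyl 2-{2-[(tert-butyldimethylsilyloxy)methyl]-4,6-dimethoxyphenoxy}-6-(methoxymethoxy)-4-methylbenzoate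
Product: 20 methyl 2-hydroxy-6-[2-(hydroxymethyl)-4,6-dimethoxyphenoxy]-4-methylbenzoate
Conditions: HCl (0.5 M), MeOH, rt
Reagents that add atoms: none
Why: Acid-catalysed acetal exchange frees the phenol (the acetal carbon leaves as dimethoxymethane) and methanolysis cleaves the primary silyl ether in the same operation; the methyl ester is inert in methanol, and dilute acid at room temperature is chosen to keep the benzylic alcohol from ionising.

Step 11
Reactants: 20 methyl 2-hydroxy-6-[2-(hydroxymethyl)-4,6-dimethoxyphenoxy]-4-methylbenzoate, 21 prenyl bromide (1-bromo-3-methylbut-2-ene)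
Product: 22 methyl 2-[2-(hydroxymethyl)-4,6-dimethoxyphenoxy]-4-methyl-6-[(3-methylbut-2-en-1-yl)oxy]benzoate
Conditions: K2CO3, DMF, rt
Reagents that add atoms: none
Why: Williamson ether synthesis: the carbonate deprotonates only the phenol, the benzylic alcohol stays neutral, and the phenoxide displaces bromide at the primary allylic carbon (SN2).

## Compound list

1 | orcinol (5-methylbenzene-1,3-diol) | Cc1cc(O)cc(O)c1 | starting material
2 | 3-(methoxymethoxy)-5-methylphenol | COCOc1cc(C)cc(O)c1 | intermediate
3 | 3-(methoxymethoxy)-5-methylphenyl N-(propan-2-yl)carbamate | COCOc1cc(C)cc(OC(=O)NC(C)C)c1 | intermediate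
4 | 3-(methoxymethoxy)-5-methylphenyl N-(tert-butyldimethylsilyl)-N-(propan-2-yl)carbamate | COCOc1cc(C)cc(OC(=O)N(C(C)C)[Si](C)(C)C(C)(C)C)c1 | intermediate (not isolated)
5 | 2-lithio derivative of 4, lithium on the carbon between the two oxygens | COCOc1cc(C)cc(OC(=O)N(C(C)C)[Si](C)(C)C(C)(C)C)c1[Li] | intermediate (not isolated)
6 | 3-(methoxymethoxy)-5-methyl-2-(trimethylsilyl)phenyl N-(tert-butyldimethylsilyl)-N-(propan-2-yl)carbamate | COCOc1cc(C)cc(OC(=O)N(C(C)C)[Si](C)(C)C(C)(C)C)c1[Si](C)(C)C | intermediate (not isolated)
7 | 3-(methoxymethoxy)-5-methyl-2-(trimethylsilyl)phenyl N-(propan-2-yl)carbamate | COCOc1cc(C)cc(OC(=O)NC(C)C)c1[Si](C)(C)C | intermediate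
8 | 3-(methoxymethoxy)-5-methyl-2-(trimethylsilyl)phenol (present as its DBU-H phenoxide) | COCOc1cc(C)cc(O)c1[Si](C)(C)C | intermediate (not isolated)
9 | 3-(methoxymethoxy)-5-methyl-2-(trimethylsilyl)phenyl trifluoromethanesulfonate | COCOc1cc(C)cc(OS(=O)(=O)C(F)(F)F)c1[Si](C)(C)C | intermediate
10 | 2,4-dimethoxyphenol | COc1ccc(O)c(OC)c1 | starting material
11 | 2-hydroxy-3,5-dimethoxybenzaldehyde | COc1cc(C=O)c(O)c(OC)c1 | intermediate
12 | 2-(hydroxymethyl)-4,6-dimethoxyphenol | COc1cc(CO)c(O)c(OC)c1 | intermediate
13 | 2-[(tert-butyldimethylsilyloxy)methyl]-4,6-dimethoxyphenol | COc1cc(CO[Si](C)(C)C(C)(C)C)c(O)c(OC)c1 | intermediate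
14 | carbon dioxide | O=C=O | starting material
15 | potassium 2-[(tert-butyldimethylsilyloxy)methyl]-4,6-dimethoxyphenoxide | COc1cc(CO[Si](C)(C)C(C)(C)C)c([O-])c(OC)c1.[K+] | intermediate (not isolated)
16 | 3-(methoxymethoxy)-5-methylbenzyne (3-(methoxymethoxy)-5-methyl-1,2-didehydrobenzene) | COCOC1=CC(C)=CC#C1 | intermediate (not isolated)
17 | potassium 2-{2-[(tert-butyldimethylsilyloxy)methyl]-4,6-dimethoxyphenoxy}-6-(methoxymethoxy)-4-methylbenzenide (aryl anion at C1 of ring A) | COCOc1cc(C)cc(Oc2c(CO[Si](C)(C)C(C)(C)C)cc(OC)cc2OC)[c-]1.[K+] | intermediate (not isolated)
18 | 2-{2-[(tert-butyldimethylsilyloxy)methyl]-4,6-dimethoxyphenoxy}-6-(methoxymethoxy)-4-methylbenzoic acid | OC(=O)c1c(OCOC)cc(C)cc1Oc1c(CO[Si](C)(C)C(C)(C)C)cc(OC)cc1OC | intermediate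
19 | methyl 2-{2-[(tert-butyldimethylsilyloxy)methyl]-4,6-dimethoxyphenoxy}-6-(methoxymethoxy)-4-methylbenzoate | COC(=O)c1c(OCOC)cc(C)cc1Oc1c(CO[Si](C)(C)C(C)(C)C)cc(OC)cc1OC | intermediate
20 | methyl 2-hydroxy-6-[2-(hydroxymethyl)-4,6-dimethoxyphenoxy]-4-methylbenzoate | COC(=O)c1c(O)cc(C)cc1Oc1c(CO)cc(OC)cc1OC | intermediate
21 | prenyl bromide (1-bromo-3-methylbut-2-ene) | CC(C)=CCBr | starting material
22 | methyl 2-[2-(hydroxymethyl)-4,6-dimethoxyphenoxy]-4-methyl-6-[(3-methylbut-2-en-1-yl)oxy]benzoate | COC(=O)c1c(OCC=C(C)C)cc(C)cc1Oc1c(CO)cc(OC)cc1OC | target

## Step count and least certain steps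

Total: 11 steps. Longest linear sequence: 8 steps (steps 1–4 and 8–11). Steps 5–7 are a three-step branch that joins in step 8.

Step 8 (bears the label "Proposed new method:").
- Most likely failure: protonation of the aryl anion outrunning carboxylation, because little CO2 is dissolved and traces of proton donors are hard to exclude. In addition, reversible carbonation of the phenoxide oxygen lowers the concentration of the oxygen nucleophile and offers the aryne a second, carboxylate-type nucleophile. Fluoride-induced loss of the silyl ether would add a proton source.
- Fallback with known chemistry, from 9 and 13 back to 18: aryne O-arylation under the usual protic regime (CsF, MeCN, rt, the phenol itself as proton donor) should give the proton-quenched diaryl ether F1. Directed ortho-metalation (n-BuLi, TMEDA, THF, −78 → −20 °C) should occur at the ring A carbon between the acetal oxygen and the aryloxy oxygen to give the aryllithium F2. A chelating acetal plus an inductively withdrawing aryloxy group is a stronger pair of directors than the two methoxy groups of ring B. Quenching with CO2 and mild acidification returns to 18.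

Step 3.
- Most likely failure: activation of the methoxymethyl acetal by the silyl triflate during N-silylation, or incomplete N-silylation followed by loss of isocyanate from the N-lithio carbamate. If the mixture warms before the quench, anionic ortho-Fries migration of the carbamoyl group is also possible.
- Fallback, from 2 back to 8 and then 9: acylation of 2 with ClCONEt2 (K2CO3, MeCN) gives the N,N-diethylcarbamate F3, which needs no protection on nitrogen. s-BuLi/TMEDA in THF at −78 °C gives the ortho-lithiated carbamate F4, and TMSCl gives the C-silyl carbamate F5. Reductive cleavage with LiAlH4 in THF gives phenol 8, here isolated, and PhNTf2/Et3N converts it to 9.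

Step 10.
- Most likely failure: ionisation of the benzylic alcohol in acidic methanol (methyl ether formation or Friedel–Crafts-type self-condensation) before the aryl acetal is fully cleaved.
- Fallback, from 19 to 22 without passing through 20: the acetal alone is removed under non-protic conditions (TMSOTf, 2,2'-bipyridyl, CH2Cl2, 0 °C), which gives the aryl trimethylsilyl ether F6. Water then gives the phenol F7 with the benzylic silyl ether intact. Prenylation (21, K2CO3, DMF) gives the silyl ether of the target F8, and TBAF in THF buffered with AcOH releases 22. The benzylic oxygen is then never free in acid, and the prenylation has only one hydroxyl group to choose from.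

Step 5.
- Most likely failure: condensation of the very electron-rich phenol with formaldehyde to diarylmethanes, or attack at the carbons activated by the methoxy groups if the magnesium template forms incompletely.
- Fallback, from 10 directly to 12: boron-templated ortho-hydroxymethylation (PhB(OH)2, (CH2O)n, EtCO2H cat., toluene, reflux with removal of water) gives the benzodioxaborin F9. Exchange with propane-1,3-diol frees 12, which also makes the reduction of step 6 unnecessary.

Step 7.
- Most likely failure: silylation of the phenol oxygen in competition with the alcohol, or of both oxygens.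
- Fallback, from 12 back to 13: exhaustive silylation (excess TBSCl, imidazole, DMF) gives the bis-silyl ether F10, and K2CO3 in MeOH at rt cleaves only the aryl silyl ether.

## Further compounds

F1 | step 8 | tert-butyl({3,5-dimethoxy-2-[3-(methoxymethoxy)-5-methylphenoxy]phenyl}methoxy)dimethylsilane | COCOc1cc(C)cc(Oc2c(CO[Si](C)(C)C(C)(C)C)cc(OC)cc2OC)c1
F2 | step 8 | 2-lithio derivative of F1, lithium on the ring A carbon between the acetal oxygen and the aryloxy oxygen | COCOc1cc(C)cc(Oc2c(CO[Si](C)(C)C(C)(C)C)cc(OC)cc2OC)c1[Li]
F3 | step 3 | 3-(methoxymethoxy)-5-methylphenyl N,N-diethylcarbamate | COCOc1cc(C)cc(OC(=O)N(CC)CC)c1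
F4 | step 3 | 2-lithio derivative of F3, lithium on the carbon between the two oxygens | COCOc1cc(C)cc(OC(=O)N(CC)CC)c1[Li]
F5 | step 3 | 3-(methoxymethoxy)-5-methyl-2-(trimethylsilyl)phenyl N,N-diethylcarbamate | COCOc1cc(C)cc(OC(=O)N(CC)CC)c1[Si](C)(C)C
F6 | step 10 | methyl 2-{2-[(tert-butyldimethylsilyloxy)methyl]-4,6-dimethoxyphenoxy}-4-methyl-6-[(trimethylsilyl)oxy]benzoate | COC(=O)c1c(O[Si](C)(C)C)cc(C)cc1Oc1c(CO[Si](C)(C)C(C)(C)C)cc(OC)cc1OC
F7 | step 10 | methyl 2-{2-[(tert-butyldimethylsilyloxy)methyl]-4,6-dimethoxyphenoxy}-6-hydroxy-4-methylbenzoate | COC(=O)c1c(O)cc(C)cc1Oc1c(CO[Si](C)(C)C(C)(C)C)cc(OC)cc1OC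
F8 | step 10 | methyl 2-{2-[(tert-butyldimethylsilyloxy)methyl]-4,6-dimethoxyphenoxy}-4-methyl-6-[(3-methylbut-2-en-1-yl)oxy]benzoate | COC(=O)c1c(OCC=C(C)C)cc(C)cc1Oc1c(CO[Si](C)(C)C(C)(C)C)cc(OC)cc1OC
F9 | step 5 | 6,8-dimethoxy-2-phenyl-4H-1,3,2-benzodioxaborinine | COc1cc(OC)c2OB(c3ccccc3)OCc2c1
F10 | step 7 | tert-butyl{2-[(tert-butyldimethylsilyloxy)methyl]-4,6-dimethoxyphenoxy}dimethylsilane | COc1cc(CO[Si](C)(C)C(C)(C)C)c(O[Si](C)(C)C(C)(C)C)c(OC)c1
A1 | alternative 1 | 6-methyl-4-[(3-methylbut-2-en-1-yl)oxy]-1-benzofuran-3(2H)-one | O=C1COc2cc(C)cc(OCC=C(C)C)c12
A2 | alternative 1 | (E)-6-[(tert-butyldimethylsilyl)oxy]-1-methoxyhex-4-en-1-yn-3-one | COC#CC(=O)/C=C/CO[Si](C)(C)C(C)(C)C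
A3 | alternative 1 | 6'-{[(tert-butyldimethylsilyl)oxy]methyl}-2'-methoxy-6-methyl-4-[(3-methylbut-2-en-1-yl)oxy]-3H-spiro[1-benzofuran-2,1'-cyclohex-2-ene]-3,4'-dione, racemic mixture of diastereomers | O=C1c2c(OCC=C(C)C)cc(C)cc2OC13C(OC)=CC(=O)CC3CO[Si](C)(C)C(C)(C)C
A4 | alternative 1 | 6'-{[(tert-butyldimethylsilyl)oxy]methyl}-2'-methoxy-6-methyl-4-[(3-methylbut-2-en-1-yl)oxy]-3H-spiro[1-benzofuran-2,1'-cyclohexa-2,5-diene]-3,4'-dione, racemic | O=C1c2c(OCC=C(C)C)cc(C)cc2OC13C(OC)=CC(=O)C=C3CO[Si](C)(C)C(C)(C)C
A5 | alternative 1 | methyl 2-{2-[(tert-butyldimethylsilyloxy)methyl]-4-hydroxy-6-methoxyphenoxy}-4-methyl-6-[(3-methylbut-2-en-1-yl)oxy]benzoate | COC(=O)c1c(OCC=C(C)C)cc(C)cc1Oc1c(CO[Si](C)(C)C(C)(C)C)cc(O)cc1OC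
A6 | alternative 2 | 1-methoxy-3-methyl-1-(trimethylsilyloxy)buta-1,3-diene | COC(O[Si](C)(C)C)=CC(C)=C
A7 | alternative 2 | methyl 3-{2-[(tert-butyldimethylsilyloxy)methyl]-4,6-dimethoxyphenoxy}prop-2-ynoate | COC(=O)C#COc1c(CO[Si](C)(C)C(C)(C)C)cc(OC)cc1OC
A8 | alternative 2 | methyl 2-{2-[(tert-butyldimethylsilyloxy)methyl]-4,6-dimethoxyphenoxy}-6-hydroxy-4-methylbenzoate | COC(=O)c1c(O)cc(C)cc1Oc1c(CO[Si](C)(C)C(C)(C)C)cc(OC)cc1OC
A9 | alternative 3 | methyl 6-methyl-4-[(3-methylbut-2-en-1-yl)oxy]-2-oxo-2H-pyran-3-carboxylate | COC(=O)C1=C(OCC=C(C)C)C=C(C)OC1=O
A10 | alternative 3 | tert-butyl{[2-(ethynyloxy)-3,5-dimethoxyphenyl]methoxy}dimethylsilane | C#COc1c(CO[Si](C)(C)C(C)(C)C)cc(OC)cc1OC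
A11 | alternative 3 | methyl 2-{2-[(tert-butyldimethylsilyloxy)methyl]-4,6-dimethoxyphenoxy}-4-methyl-6-[(3-methylbut-2-en-1-yl)oxy]benzoate | COC(=O)c1c(OCC=C(C)C)cc(C)cc1Oc1c(CO[Si](C)(C)C(C)(C)C)cc(OC)cc1OC
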